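I want to know how much left-handed product beta holds after its short time at low partner, how much theta holds after its long time at high partner, and which holds more.

common to all: left-handed substrate 0.55 M; right-handed substrate 0.55 M; racemization catalyst 55 mM; precatalyst 11 mM

| charge | partner | remark | time |
|---|---|---|---|
| violet | 0.87 M | run made earlier |  |
| ochre | 1.6 M | run made earlier |  |
| beta | 0.600 M |  | 2.5 min |
| theta | 1.38 M |  | 8.0 min |

| run | time / min | left-handed product / % | left-handed substrate / % |
|---|---|---|---|
| violet | 0.333 | 0.6 | 49.5 |
| violet | 0.833 | 2.0 | 47.3 |
| violet | 1.50 | 4.8 | 45.7 |
| violet | 2.50 | 8.9 | 43.0 |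
| violet | 3.00 | 10.5 | 42.2 |
| violet | 4.00 | 14.1 | 39.6 |
| violet | 6.00 | 18.8 | 36.4 |
| ochre | 0.417 | 1.6 | 48.0 |
| ochre | 0.667 | 4.4 | 46.2 |
| ochre | 1.00 | 6.9 | 43.8 |
| ochre | 1.50 | 10.2 | 42.5 |
| ochre | 2.50 | 16.2 | 37.2 |
| ochre | 4.00 | 23.8 | 32.4 |
| ochre | 6.00 | 31.1 | 26.7 |

(scatter of a reading: 0.3 percentage points)

- free catalyst is single-handed; left-handed substrate and right-handed substrate are mirror images of each other, charged as a racemate, each of them at the stated concentration

- which one finishes higher in amount of left-handed product, in percent of the left-handed substrate and right-handed substrate together charged ("neither" within 2 percentage points) (beta / theta / neither)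
- amount of left-handed product at the end, in percent of the left-handed substrate and right-handed substrate together charged, beta
- amount of left-handed product at the end, in percent of the left-handed substrate and right-handed substrate together charged, theta

In the violet run, the rate of left-handed product between 1.50 min and 4.00 min, divided by the mean left-handed substrate, gives a pseudo-first-order constant of 0.0872 min⁻¹. I scale it with [partner] and divide it by the reciprocal of the working time, which gives one dimensionless number, the exposure: how many lifetimes of capture a left-handed substrate molecule has sat through. From a closed pool, product is half the charge times one minus exp(−exposure). Violet reads 2.0% at 0.833 min, below this law, which puts the induction period at 0.345 min, and I subtract that from the time.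

Beta then has exposure 0.130 and theta 1.06, so my reckoning gives 6.08% and 32.7%, and theta stands higher.

Is one number enough? Ochre at 6.00 min has exposure 0.907, which gives 29.8%, but it reads 31.1%. Product plus left-handed substrate there is 57.8%, above the left-handed share of the charge, 50.0%, so the pool is being refilled. The ochre reading stands 1.3 percentage points above the law, so one number does not describe that flask exactly, and that gap belongs to ochre, so I leave my theta figure as it stands.

The forecast gives 6% (5% to 7%) for beta and 33.5% (30.5% to 36.5%) for theta: “Theta finishes clearly higher”.

The flask gives 5.74% for beta and 33.3% for theta.

    partner + free catalyst + left-handed substrate → free catalyst + left-handed product (k = 0.170 L² mol⁻² s⁻¹)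
    partner + free catalyst + right-handed substrate → free catalyst + right-handed product (k = 0.0690 L² mol⁻² s⁻¹)
    left-handed substrate + racemization catalyst ⇌ right-handed substrate + racemization catalyst, rate k3*[racemization catalyst]*[left-handed substrate] forward; the back reaction follows from the equilibrium constant (k = 0.210 L mol⁻¹ s⁻¹)
    partner + precatalyst → free catalyst + spent reagent (k = 0.0540 L mol⁻¹ s⁻¹)

With the reaction of left-handed substrate to right-handed substrate struck out both ways, theta gives 30.3% at 8.0 min. Theta's exposure of 1.06, carried to the neighbour charged with 0.83 M of partner for the same time, becomes 0.637, which gives 23.6%, and that flask holds 21.9%.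

The earlier runs and the new flask come from a simulation for substances that don't exist, and the scatter is random.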